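The flavone is cut at the bond between C2 of the γ-pyrone ring and C1' of the resorcinol ring. The key step exploits the lone C2–H of a 3-prenylchromone: once C3 carries the prenyl group it is the only C–H on the pyrone ring, and it is acidified by O1 and the C4 carbonyl. A hindered zinc amide therefore turns this normally electrophilic carbon into a nucleophile, which is cross-coupled in the same flask with silyl-protected 4-bromoresorcinol, whose bromine sits on the carbon that becomes C1'. One operation gives the complete flavone skeleton from 5-silyloxy-7-methoxy-3-prenylchromone and 1-bromo-2,4-bis(silyloxy)benzene; only fluoride desilylation remains.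

Key step: step 5

Remark: the target has no stereocentre and no stereogenic double bond (the prenyl alkene carries two methyl groups), so it is achiral and no step has to control configuration. Because a 3-prenyl group next to a free 2'-hydroxyl is acid-sensitive, all protecting groups are silyl ethers removed by fluoride.

Step 1
Reactants: 1 2',6'-dihydroxy-4'-methoxyacetophenone
Product: 2 (E)-1-(2,6-dihydroxy-4-methoxyphenyl)-3-(dimethylamino)prop-2-en-1-one
Conditions: DMF-DMA (1.5 equiv), toluene, 90 °C
Reagents that add atoms: N,N-dimethylformamide dimethyl acetal, COC(OC)N(C)C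
Why: Enaminone formation by condensation of the methyl ketone with the amide acetal is the standard entry to chromones from 2-hydroxyacetophenones; the two chelated ortho-hydroxyls should resist O-methylation and the E-enaminone is the thermodynamic isomer.

Step 2
Reactants: 2 (E)-1-(2,6-dihydroxy-4-methoxyphenyl)-3-(dimethylamino)prop-2-en-1-one
Product: 4 5-hydroxy-7-methoxy-3-(3-methylbut-2-en-1-yl)-4H-chromen-4-one, via 2-(dimethylamino)chromanone adduct 3 (not isolated)
Conditions: prenyl bromide (1.5 equiv), DMF, 70 °C
Reagents that add atoms: prenyl bromide (1-bromo-3-methylbut-2-ene), CC(C)=CCBr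
Why: In this tandem C-alkylation/cyclisation of an o-hydroxyaryl enaminone, the enamine-type α-carbon should attack the primary terminus of the allylic bromide (SN2), an ortho-hydroxyl traps the iminium (6-exo-trig) to give 3, and loss of dimethylamine gives the 3-prenylchromone while the released amine buffers the HBr.

Step 3
Reactants: 4 5-hydroxy-7-methoxy-3-(3-methylbut-2-en-1-yl)-4H-chromen-4-one
Product: 5 5-(tert-butyldimethylsilyloxy)-7-methoxy-3-(3-methylbut-2-en-1-yl)-4H-chromen-4-one
Conditions: TBSOTf (1.3 equiv), 2,6-lutidine (2 equiv), CH2Cl2, 0 °C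
Reagents that add atoms: tert-butyldimethylsilyl triflate, CC(C)(C)[Si](C)(C)OS(=O)(=O)C(F)(F)F
Why: Silyl ether formation on the hydrogen-bonded 5-hydroxyl needs the reactive silyl triflate, lutidine keeps the medium non-acidic for the prenyl alkene, and the acidic phenol is masked before the zinc amide is used.

Step 4
Reactants: 6 4-bromoresorcinol
Product: 7 1-bromo-2,4-bis(tert-butyldimethylsilyloxy)benzene
Conditions: TBSCl (2.4 equiv), imidazole (5 equiv), DMF, rt
Reagents that add atoms: tert-butyldimethylsilyl chloride, CC(C)(C)[Si](C)(C)Cl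
Why: Standard imidazole-promoted silylation of both phenols gives a coupling partner without acidic protons that could quench the organozinc.

Step 5
Reactants: 5 5-(tert-butyldimethylsilyloxy)-7-methoxy-3-(3-methylbut-2-en-1-yl)-4H-chromen-4-one; 7 1-bromo-2,4-bis(tert-butyldimethylsilyloxy)benzene
Product: 9 2-[2,4-bis(tert-butyldimethylsilyloxy)phenyl]-5-(tert-butyldimethylsilyloxy)-7-methoxy-3-(3-methylbut-2-en-1-yl)-4H-chromen-4-one, via chromon-2-ylzinc chloride 8 (not isolated)
Conditions: TMPZnCl·LiCl (1.3 equiv), THF, 25 °C; then 7, Pd(OAc)2 (3 mol %), SPhos (6 mol %), THF, 50 °C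
Reagents that add atoms: none
Why: The TMP-zinc amide removes the C2 proton, the only C–H of the pyranone ring once C3 is alkylated and the most acidic one of 5 because the carbanion sits on an sp2 carbon bound to O1 and β to the C4 carbonyl, to give the C2-zinc species 8; Pd(0)/SPhos then inserts into the C–Br bond of 7, the chromonyl group passes from zinc to palladium and reductive elimination forms the C2–C1' bond. The closest known reaction type is the regioselective zincation of chromones with TMP-zinc bases followed by Negishi coupling to flavones. No ring is closed and no stereocentre is formed. The step needs site selectivity in the metalation, which the prenyl group at C3 secures by blocking the only competing pyranone position, while the arene C6–H and C8–H and the allylic CH2 are too weakly acidic for this mild amide; it also needs chemoselectivity, which the covalent C–Zn bond should provide by leaving the C4 carbonyl, the silyl ethers and the prenyl alkene untouched. The position of the new bond on the B ring is fixed by the bromine of 7, which sits para to one oxygen and ortho to the other.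

Step 6
Reactants: 9 2-[2,4-bis(tert-butyldimethylsilyloxy)phenyl]-5-(tert-butyldimethylsilyloxy)-7-methoxy-3-(3-methylbut-2-en-1-yl)-4H-chromen-4-one
Product: 10 2-(2,4-dihydroxyphenyl)-5-hydroxy-7-methoxy-3-(3-methylbut-2-en-1-yl)-4H-chromen-4-one
Conditions: TBAF (3.5 equiv), AcOH (3.5 equiv), THF, 0 °C to rt
Reagents that add atoms: none
Why: Fluoride-mediated desilylation should cleave all three aryl silyl ethers under buffered, non-acidic conditions that leave the 7-methyl ether alone and avoid acid-promoted cyclisation of the prenyl group onto the 2'-hydroxyl.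

Compound list
1 | 2',6'-dihydroxy-4'-methoxyacetophenone | CC(=O)c1c(O)cc(OC)cc1O | starting material
2 | (E)-1-(2,6-dihydroxy-4-methoxyphenyl)-3-(dimethylamino)prop-2-en-1-one | CN(C)/C=C/C(=O)c1c(O)cc(OC)cc1O | intermediate
3 | 2-(dimethylamino)-5-hydroxy-7-methoxy-3-(3-methylbut-2-en-1-yl)chroman-4-one (racemic mixture of diastereomers, not isolated) | COc1cc(O)c2C(=O)C(CC=C(C)C)C(N(C)C)Oc2c1 | intermediate
4 | 5-hydroxy-7-methoxy-3-(3-methylbut-2-en-1-yl)-4H-chromen-4-one | COc1cc(O)c2c(=O)c(CC=C(C)C)coc2c1 | intermediate
5 | 5-(tert-butyldimethylsilyloxy)-7-methoxy-3-(3-methylbut-2-en-1-yl)-4H-chromen-4-one | COc1cc(O[Si](C)(C)C(C)(C)C)c2c(=O)c(CC=C(C)C)coc2c1 | intermediate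
6 | 4-bromoresorcinol (4-bromobenzene-1,3-diol) | Oc1ccc(Br)c(O)c1 | starting material
7 | 1-bromo-2,4-bis(tert-butyldimethylsilyloxy)benzene | CC(C)(C)[Si](C)(C)Oc1ccc(Br)c(O[Si](C)(C)C(C)(C)C)c1 | intermediate
8 | [5-(tert-butyldimethylsilyloxy)-7-methoxy-3-(3-methylbut-2-en-1-yl)-4-oxo-4H-chromen-2-yl]zinc chloride (LiCl complex, not isolated) | COc1cc(O[Si](C)(C)C(C)(C)C)c2c(=O)c(CC=C(C)C)c([Zn]Cl)oc2c1 | intermediate
9 | 2-[2,4-bis(tert-butyldimethylsilyloxy)phenyl]-5-(tert-butyldimethylsilyloxy)-7-methoxy-3-(3-methylbut-2-en-1-yl)-4H-chromen-4-one | COc1cc(O[Si](C)(C)C(C)(C)C)c2c(=O)c(CC=C(C)C)c(-c3ccc(O[Si](C)(C)C(C)(C)C)cc3O[Si](C)(C)C(C)(C)C)oc2c1 | intermediate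
10 | 2-(2,4-dihydroxyphenyl)-5-hydroxy-7-methoxy-3-(3-methylbut-2-en-1-yl)-4H-chromen-4-one | COc1cc(O)c2c(=O)c(CC=C(C)C)c(-c3ccc(O)cc3O)oc2c1 | target

Total step count: 6. Longest linear sequence: 5 steps (steps 1, 2, 3, 5, 6); step 4 is a one-step side branch.

Steps most likely to fail

Step 5. The metalation at C2 may be incomplete. Alternatively, the hindered, electron-rich aryl bromide may undergo oxidative addition and transmetalation so slowly that the zinc species is protonated before it couples. The fallback sets out from 5 and 7 and comes back at 9. It uses the native electrophilicity of C2 instead of its metalation. Magnesium insertion into 7 (Mg, LiCl, THF) should give [2,4-bis(tert-butyldimethylsilyloxy)phenyl]magnesium bromide F1. Copper-catalysed conjugate addition of this Grignard reagent to 5 in the presence of TMSCl (CuBr·SMe2, THF, −40 °C) should give the racemic silyl enol ether 2-[2,4-bis(tert-butyldimethylsilyloxy)phenyl]-5-(tert-butyldimethylsilyloxy)-7-methoxy-3-(3-methylbut-2-en-1-yl)-4-(trimethylsilyloxy)-2H-chromene F2. DDQ (CH2Cl2, 0 °C) then abstracts the C2 hydride, and loss of the trimethylsilyl group from the resulting 4-siloxybenzopyrylium ion gives 9.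

Step 2. Alkylation may occur at oxygen or nitrogen of the enaminone instead of carbon, or the ammonium salt formed may close unreacted enaminone to the 3-unsubstituted chromone. The fallback sets out from 2 and comes back at 4. Iodocyclisation of 2 (I2, CHCl3, rt) should give 5-hydroxy-3-iodo-7-methoxy-4H-chromen-4-one F3. Stille coupling with tributyl(3-methylbut-2-en-1-yl)stannane (Pd(PPh3)4, DMF, 80 °C) then installs the linear prenyl group and gives 4.

Step 3. Silylation of the chelated 5-hydroxyl may stall, or the peri silyl ether may be lost by hydrolysis during purification, which would leave an acidic phenol for the zinc amide. The fallback sets out from 4 and comes back at 10. It uses an ester in place of the silyl ether. Acylation (pivaloyl chloride, pyridine, DMAP, CH2Cl2) should give 7-methoxy-3-(3-methylbut-2-en-1-yl)-4-oxo-4H-chromen-5-yl pivalate F4. Zincation as in step 5 gives the ester-tolerant [7-methoxy-3-(3-methylbut-2-en-1-yl)-4-oxo-5-(pivaloyloxy)-4H-chromen-2-yl]zinc chloride F5. Negishi coupling with 7 gives 2-[2,4-bis(tert-butyldimethylsilyloxy)phenyl]-7-methoxy-3-(3-methylbut-2-en-1-yl)-4-oxo-4H-chromen-5-yl pivalate F6. Methanolysis (K2CO3, MeOH, rt) removes the pivalate and both aryl silyl ethers to give 10.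

Further compounds
F1 | step 5 | [2,4-bis(tert-butyldimethylsilyloxy)phenyl]magnesium bromide | CC(C)(C)[Si](C)(C)Oc1ccc([Mg]Br)c(O[Si](C)(C)C(C)(C)C)c1
F2 | step 5 | 2-[2,4-bis(tert-butyldimethylsilyloxy)phenyl]-5-(tert-butyldimethylsilyloxy)-7-methoxy-3-(3-methylbut-2-en-1-yl)-4-(trimethylsilyloxy)-2H-chromene (racemic) | COc1cc(O[Si](C)(C)C(C)(C)C)c2C(O[Si](C)(C)C)=C(CC=C(C)C)C(c3ccc(O[Si](C)(C)C(C)(C)C)cc3O[Si](C)(C)C(C)(C)C)Oc2c1
F3 | step 2 | 5-hydroxy-3-iodo-7-methoxy-4H-chromen-4-one | COc1cc(O)c2c(=O)c(I)coc2c1
F4 | step 3 | 7-methoxy-3-(3-methylbut-2-en-1-yl)-4-oxo-4H-chromen-5-yl pivalate | COc1cc(OC(=O)C(C)(C)C)c2c(=O)c(CC=C(C)C)coc2c1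
F5 | step 3 | [7-methoxy-3-(3-methylbut-2-en-1-yl)-4-oxo-5-(pivaloyloxy)-4H-chromen-2-yl]zinc chloride | COc1cc(OC(=O)C(C)(C)C)c2c(=O)c(CC=C(C)C)c([Zn]Cl)oc2c1
F6 | step 3 | 2-[2,4-bis(tert-butyldimethylsilyloxy)phenyl]-7-methoxy-3-(3-methylbut-2-en-1-yl)-4-oxo-4H-chromen-5-yl pivalate | COc1cc(OC(=O)C(C)(C)C)c2c(=O)c(CC=C(C)C)c(-c3ccc(O[Si](C)(C)C(C)(C)C)cc3O[Si](C)(C)C(C)(C)C)oc2c1
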